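## Structural features

The target is a C20 gibberellin triacid. A trans-fused cyclohexane–cyclopentane pair (rings A and B) is joined through the C8–C9 bond to a bicyclo[3.2.1]octane (rings C and D), and C8 is a fully substituted bridgehead common to rings B, C and D. Ring B carries four contiguous stereocentres (C9, C10, C5, C6) next to quaternary C8. C10 and C4 are also quaternary, and C3, C4, C5 and C10 form an unbroken run of stereocentres in ring A, with the C19 and C20 carboxyls 1,3-diaxial on one face and the C3 hydroxyl axial on the other. Around ring B the large groups alternate: C15, H9, C1, H5 and C7 lie on one face, and C14, C11, C20 and C4 on the other. The fragile points are the C3–C4 β-hydroxy acid (retro-aldol and C3 epimerisation in base), the tertiary C16 carbinol (ionisation in strong acid), the epimerisable C6, and three hindered carboxyls that cannot be freed by saponification. The real difficulty is the density of quaternary and tertiary centres around ring B, above all C9, where hydrogen must stand on the more hindered side, facing the two-carbon bridge. The key step exploits that C8 is a bridgehead flanked by two carbonyl-level carbons (C6 and C9) and that C16 bears one exocyclic carbon: a 1,3-dicarbonyl radical at C8 closes ring C onto C14, and the C13 radical then closes ring D onto an alkyne at C16.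

## Logic of the disconnections

35 to 34: no skeletal bond is cut. The C19 acid is masked as a tert-butyl ester and the C16 hydroxyl as a triethylsilyl ether, both removable by acid, so no hindered ester has to be saponified next to the base-sensitive C3–C4 aldol unit. The demand is an acidolysis mild enough to spare the tertiary carbinol.

34 to 33 to 32 to 30: the C3 carbinol goes back to a ketone, the C7 and C20 carboxyls to aldehydes, and the C7 aldehyde to a vinyl group (the C7=CH2 bond is the one cleaved forward). This removes two acids and one stereocentre and leaves groups that tolerate enolate chemistry. The demands are equatorial hydride delivery at C3 and a single alkene in the molecule at the ozonolysis stage.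

30 to 28: the C3–C4 and C4–C18 bonds are cut (β-keto ester retron). Ring A and the C4 quaternary centre disappear and two trans-disposed arms on C5 and C10 remain. The forward step must make the C4 enolate attack the C3 ester and not the reverse, and must bring the methyl group in anti to the axial C20 group.

28 to 26 and 27: the C10–C1 bond is cut next to the C20 formyl group. The quaternary C10 becomes an enolisable aldehyde carbon, and the demand is addition to the enolate face opposite the C5 arm.

26 to 25 to 24: the C10–C20 bond is cut through the C10=C20 enol ether back to a C10 ketone. The ketone makes C9 and C5 epimerisable, so both can be set under thermodynamic control. The demand is olefination of a ketone that is branched on both sides.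

24 to 21 and 22 and a vinyl nucleophile: the C6–C7 and C5–C4 bonds are cut across a cyclopentenone. Two stereocentres and two side chains are removed at once. The demand is conjugate addition from the C15 face and alkylation of the resulting enolate before it equilibrates.

21 to 20: the C5=C6 bond is cut (aldol condensation retron). Ring B opens to a 1,4-keto aldehyde in which only one enolate can cyclise. The demand is that C9 settles in the cis ring fusion.

20 to 19 to 18 to 15 and 16: the C9–C10 bond is cut at an enol triflate, with 16 as an acetyl anion equivalent. This returns to a bicyclic core with only C6 and C9 functionalised. The demand is a coupling at a triflate next to a quaternary carbon.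

15 to 14 to 12 to 11 to 10: functional-group changes only (ester reduction, enol triflate formation, silylation, hydration of the C16 methylene). The auxiliary is released for recovery. The demand is exo delivery of oxygen at C16.

10 to 9: the C8–C14 and C13–C16 bonds are cut. Two rings and two stereocentres are removed and an open-chain keto ester results. The demand is face selectivity at the C8 radical and 6-endo then 5-exo regiochemistry.

9 to 6 and 7, 6 to 3 and 4, 3 to 1 and 2: the C8–C15, C11–C12 and ester C–O bonds are cut, so the chain comes from three commercial electrophiles and the chiral alcohol. The demand is clean mono-alkylation at each enolate position.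

## Other disconnections considered

Alternative 1: The cut is the C6–C8 bond; ring B is re-expanded to the cyclohexane of an ent-kauranoid in which C7 stands between C6 and C8. In the forward sense, KOtBu would deprotonate the C7 hydroxyl of the 6-mesyloxy-7-hydroxy kauranoid A2. C8 would then migrate from C7 to C6 with inversion at C6, expelling mesylate and leaving C7 as the aldehyde of A1.
- In its favour: the shift mirrors the biosynthetic contraction, delivers C6 stereospecifically from an equatorial leaving group, brings C7 in at the aldehyde level, and leaves C5, C8, C9, C10 and C13 untouched. On the control of C6 and C9 it is the better plan.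
- Against it here: A2 already holds every other difficulty of the target (two esters on quaternary carbons, the C3 oxygen, the C16 carbinol). Abundant kauranoids do not carry oxygen at both C20 and C3, so A2 would need a remote oxidation or a synthesis as long as that of the target. The base would also meet a β-silyloxy ester open to retro-aldol cleavage and an aldehyde A1 that can epimerise at C6.
- Comparison: structurally it moves the problem from ring B to the supply of A2. Mechanistically it is a stereospecific 1,2-shift, against a radical cascade that leans on an auxiliary. In step economy it would be equal or better only if A2 were a few steps from a natural kauranoid, which this oxidation pattern does not allow.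

Alternative 2: The cut removes C11; the C9–C11 and C11–C12 bonds are broken and C9 is joined to C12 in the norbornene A4. Forward, dichlorocarbene from Cl3CCO2Na would add to the exo face of the C9=C12 bond of A4, and the dichlorocyclopropane would open with chloride migration to the allylic dichloride A3, whose ring C has six members.
- In its favour: the norbornene core is a Diels–Alder product, the reagent is cheap, and dihalocarbene ring expansion of norbornenes is dependable. In the convergence of the C/D synthesis it is the equal of the chosen plan, and it needs no auxiliary.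
- Against it here: the C9=C12 bond of A4 is trisubstituted and lies between quaternary C8 and quaternary C10, so addition would be slow and would come late, on a fully built tetracycle. A3 still needs removal of two chlorines and reduction of the C9(11) double bond with hydrogen delivered to C9 from the face of the two-carbon bridge. That is the very problem the chosen plan solves by equilibration next to a C10 ketone.
- Comparison: structurally it reaches the same bicycle but leaves C9 open. Mechanistically it is a two-electron addition and electrocyclic opening with predictable regiochemistry, against a radical cascade. In step economy it is worse by the dechlorination and reduction steps and by a separate route to A4.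

Alternative 3: The cut is C5–C10 and C3–C4; rings A and B open together to the triene A6, a bicyclo[3.2.1]octane with an (E)-enal on the C6 arm and a silyloxydiene on C9. Forward, heating or Me2AlCl would bring about an intramolecular Diels–Alder reaction to A5, forming two rings, two C–C bonds and the centres C3, C4, C5 and C10 in one step.
- In its favour: the cycloaddition is suprafacial, so the relative configurations follow from the alkene geometries, and A6 could be reached from the same bicyclic keto ester 10. In bond-forming economy for rings A and B it is clearly the better plan (one step against six C–C bond-forming steps).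
- Against it here: C9 and C6 must be set beforehand without the help of a ring B ketone. The endo/exo and facial preference of a cycloaddition that creates two quaternary centres is uncertain, and the silyloxydiene is sensitive to the Lewis acid. A5 also has the wrong oxidation levels: a formyl group where the C18 methyl belongs, benzyl ethers where the C19 and C20 acids belong, and a C1=C2 bond to hydrogenate.
- Comparison: structurally the alternative is more convergent. Mechanistically it is one concerted event, against stepwise enolate chemistry in which each centre is set separately and can be corrected. In step economy the shorter skeleton assembly is offset by the redox adjustments, so the two are roughly equal; the alternative is the better in elegance, the chosen plan in control.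

Key step: step 4

Assumption: the (−)-8-phenylmenthyl ester is taken to expose the face of the C8 radical that leads to the (1R,5R) bicycle 10 as drawn; this facial sense is not proven, and the route is built on it. Atom numbers are those of the target throughout.

Step 1
Reactants: 1 (−)-8-phenylmenthol; 2 2,2,6-trimethyl-4H-1,3-dioxin-4-one
Product: 3 (−)-8-phenylmenthyl 3-oxobutanoate
Conditions: xylenes, 140 °C
Reagents that add atoms: none
Why: Thermal retro-[4+2] of the dioxinone releases acetylketene, which the hindered secondary alcohol traps (acetoacetylation); no stereocentre is formed.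

Step 2
Reactants: 3 (−)-8-phenylmenthyl 3-oxobutanoate; 4 allyl bromide
Product: 6 (−)-8-phenylmenthyl 3-oxohept-6-enoate, via dianion 5 (not isolated)
Conditions: NaH, THF, 0 °C; n-BuLi, 0 °C; 4, 0 °C → rt
Reagents that add atoms: none
Why: Acetoacetate dianion alkylation; the more basic γ-carbanion reacts with the allylic halide and gives the C11–C14 chain.

Step 3
Reactants: 6 (−)-8-phenylmenthyl 3-oxohept-6-enoate; 7 propargyl bromide
Product: 9 (−)-8-phenylmenthyl 3-oxo-2-(prop-2-yn-1-yl)hept-6-enoate (both epimers at C8), via sodium enolate 8 (not isolated)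
Conditions: NaH, THF, 0 °C; then 7 (1.0 equiv), 0 °C → rt
Reagents that add atoms: none
Why: SN2 mono-alkylation of the β-keto ester enolate with a reactive propargylic halide; the C8 epimers are of no consequence because C8 becomes a planar radical in the next step.

Step 4
Reactants: 9 (−)-8-phenylmenthyl 3-oxo-2-(prop-2-yn-1-yl)hept-6-enoate
Product: 10 (−)-8-phenylmenthyl (1R,5R)-6-methylene-2-oxobicyclo[3.2.1]octane-1-carboxylate (C8 ester, C9 ketone, C16 methylene)
Conditions: Mn(OAc)3·2H2O (2.2 equiv), degassed EtOH, rt
Reagents that add atoms: none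
Why: Mn(OAc)3 forms the manganese enolate of the β-keto ester and inner-sphere electron transfer gives the electrophilic C8 radical, in which the two C8 epimers of 9 converge. Ring C closes 6-endo-trig by attack on the terminal alkene carbon C14, the mode preferred when the ketone lies inside the forming ring and the alkene is monosubstituted, and leaves a secondary C13 radical. Ring D closes 5-exo-dig by attack of C13 on C16 of the alkyne, which is possible only with the propargyl arm axial on the new chair, so C13 follows from C8 by the bicyclic constraint. The C17 vinyl radical abstracts hydrogen from ethanol, and the second equivalent of trivalent manganese oxidises the resulting α-hydroxyethyl radical to acetaldehyde. The closest known reaction type is the Mn(OAc)3-mediated oxidative free-radical tandem cyclisation of 2-propargyl-3-oxohept-6-enoates to methylenebicyclo[3.2.1]octanones. C8 is controlled by the 8-phenylmenthyl group, whose phenyl ring stacks over one face of the planar radical so that C14 should add to the open face. The step needs face selectivity at C8 and 6-endo over 5-exo regioselectivity; the first rests on the auxiliary, the second on the position of the ketone, and the substituent at C8 prevents further oxidation of the product.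

Step 5
Reactants: 10 (−)-8-phenylmenthyl (1R,5R)-6-methylene-2-oxobicyclo[3.2.1]octane-1-carboxylate
Product: 11 (−)-8-phenylmenthyl (1R,5R,6R)-6-hydroxy-6-methyl-2-oxobicyclo[3.2.1]octane-1-carboxylate (16-OH exo, syn to C14; C17 methyl endo)
Conditions: Co(acac)2 (cat.), PhSiH3, O2 (1 atm), THF, rt
Reagents that add atoms: dioxygen, O=O
Why: Mukaiyama hydration: hydrogen-atom transfer to C17 gives the tertiary C16 radical, which takes up O2 on the exo face (away from the axial C11 hydrogen), and the peroxide is reduced by the silane. Markovnikov regiochemistry and exo attack set C16 as in the target, and a radical path avoids the cationic shifts of acid hydration.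

Step 6
Reactants: 11 (−)-8-phenylmenthyl (1R,5R,6R)-6-hydroxy-6-methyl-2-oxobicyclo[3.2.1]octane-1-carboxylate
Product: 12 (−)-8-phenylmenthyl (1R,5R,6R)-6-methyl-2-oxo-6-(triethylsilyloxy)bicyclo[3.2.1]octane-1-carboxylate
Conditions: Et3SiOTf, 2,6-lutidine, CH2Cl2, −78 °C
Reagents that add atoms: triethylsilyl trifluoromethanesulfonate, CC[Si](CC)(CC)OS(=O)(=O)C(F)(F)F
Why: Silylation of a tertiary alcohol with a silyl triflate; the low temperature and the weak base keep the ketone from forming a silyl enol ether. The ether protects O16 in the later enolate alkylation and methylation steps.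

Step 7
Reactants: 12 (−)-8-phenylmenthyl (1R,5R,6R)-6-methyl-2-oxo-6-(triethylsilyloxy)bicyclo[3.2.1]octane-1-carboxylate
Product: 14 (−)-8-phenylmenthyl 6-methyl-6-(triethylsilyloxy)-2-(trifluoromethylsulfonyloxy)bicyclo[3.2.1]oct-2-ene-1-carboxylate (C9 enol triflate, C9=C11; configuration as in 12), via potassium enolate 13 (not isolated)
Conditions: KN(SiMe3)2, THF, −78 °C; PhNTf2, −78 → 0 °C
Reagents that add atoms: N-phenylbis(trifluoromethanesulfonimide), O=S(=O)(N(c1ccccc1)S(=O)(=O)C(F)(F)F)C(F)(F)F
Why: The ketone can enolise only toward C11 (C8 is quaternary), and O-sulfonylation of the enolate gives the enol triflate. This masks the ketone during the ester reduction and activates C9 for coupling.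

Step 8
Reactants: 14 (−)-8-phenylmenthyl 6-methyl-6-(triethylsilyloxy)-2-(trifluoromethylsulfonyloxy)bicyclo[3.2.1]oct-2-ene-1-carboxylate
Product: 15 [6-methyl-6-(triethylsilyloxy)-2-(trifluoromethylsulfonyloxy)bicyclo[3.2.1]oct-2-en-1-yl]methanol (C6 primary alcohol; configuration as in 14)
Conditions: i-Bu2AlH (excess), CH2Cl2, −78 → 0 °C; aq. potassium sodium tartrate
Reagents that add atoms: none
Why: Hydride reduction of the hindered ester to the primary alcohol; the enol triflate and silyl ether are inert to the aluminium hydride at low temperature, and (−)-8-phenylmenthol is released for recovery.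

Step 9
Reactants: 15 [6-methyl-6-(triethylsilyloxy)-2-(trifluoromethylsulfonyloxy)bicyclo[3.2.1]oct-2-en-1-yl]methanol; 16 tributyl(1-ethoxyvinyl)stannane
Product: 18 1-[1-(hydroxymethyl)-6-methyl-6-(triethylsilyloxy)bicyclo[3.2.1]oct-2-en-2-yl]ethanone (C10 acetyl on C9, C9=C11), via ethoxydiene 17 (not isolated)
Conditions: Pd(PPh3)4 (cat.), LiCl, 1,4-dioxane, 90 °C; then 1 M HCl, THF, rt
Reagents that add atoms: water, O
Why: Stille coupling: oxidative addition of zerovalent palladium to the enol triflate (assisted by chloride) and transfer of the α-ethoxyvinyl group, an acetyl anion equivalent known to couple with enol triflates next to quaternary carbons. Mild acid hydrolysis of the very labile enol ether gives the methyl enone, which brings in C10 and C5.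

Step 10
Reactants: 18 1-[1-(hydroxymethyl)-6-methyl-6-(triethylsilyloxy)bicyclo[3.2.1]oct-2-en-2-yl]ethanone
Product: 19 1-[1-(hydroxymethyl)-6-methyl-6-(triethylsilyloxy)bicyclo[3.2.1]octan-2-yl]ethanone (C9 epimers, in equilibrium with the cyclic hemiketal)
Conditions: H2 (1 atm), Pd/C (cat.), EtOAc, rt
Reagents that add atoms: none
Why: Heterogeneous hydrogenation of the conjugated C9=C11 bond, the only alkene present. Hydrogen should add mainly from the face away from the two-carbon bridge, but the C9 configuration is not relied on because it is equilibrated in step 12.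

Step 11
Reactants: 19 1-[1-(hydroxymethyl)-6-methyl-6-(triethylsilyloxy)bicyclo[3.2.1]octan-2-yl]ethanone
Product: 20 2-acetyl-6-methyl-6-(triethylsilyloxy)bicyclo[3.2.1]octane-1-carbaldehyde (C6 aldehyde; C9 epimers)
Conditions: DMP (triacetoxyperiodinane), NaHCO3, CH2Cl2, rt
Reagents that add atoms: none
Why: Dess–Martin oxidation of the neopentyl primary alcohol to a non-enolisable aldehyde under buffered, non-epimerising conditions.

Step 12
Reactants: 20 2-acetyl-6-methyl-6-(triethylsilyloxy)bicyclo[3.2.1]octane-1-carbaldehyde
Product: 21 tricyclic enone (rings B, C, D: C10 ketone, C5=C6, H9 syn to C15, 16-OSiEt3)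
Conditions: KOH, MeOH, 60 °C
Reagents that add atoms: none
Why: Intramolecular aldol condensation of a 1,4-keto aldehyde: only the methyl enolate (C5) can reach the aldehyde to close a five-membered ring, and E1cB loss of water gives the cyclopentenone. C9, now α to the ketone, equilibrates to the cis ring fusion (C10 axial on ring C, H9 syn to C15), because a trans-fused cyclopentenone cannot be accommodated on the rigid chair of ring C.

Step 13
Reactants: 21 tricyclic enone; 22 tert-butyl bromoacetate
Product: 24 tricyclic ketone with 6-vinyl on the C15 face and 5-(tert-butoxycarbonylmethyl) trans to it (C10 ketone), via lithium enolate 23 (not isolated)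
Conditions: (CH2=CH)2CuLi [from CH2=CHLi and CuBr·SMe2], THF, −78 °C; then HMPA, 22, −78 → −30 °C
Reagents that add atoms: lithium divinylcuprate, [Li+].C=C[Cu-]C=C
Why: Conjugate addition of the cuprate to the cyclopentenone occurs anti to the pseudo-axial C14 on C8, which places the vinyl group (future C7) on the C15 face. The regiodefined C5 enolate is alkylated by the reactive α-bromo ester trans to the new vinyl group (three-component coupling), and this trans arrangement is also the thermodynamic one at the epimerisable C5.

Step 14
Reactants: 24 tricyclic ketone with 6-vinyl and 5-(tert-butoxycarbonylmethyl) groups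
Product: 25 C10 (methoxymethylene) enol ether of 24 (E/Z mixture)
Conditions: Ph3P(CH2OMe)Cl, KN(SiMe3)2, THF, 0 → 50 °C
Reagents that add atoms: (methoxymethyl)triphenylphosphonium chloride, COC[P+](c1ccccc1)(c1ccccc1)c1ccccc1.[Cl-]
Why: Wittig methoxymethylenation, the standard one-carbon homologation of a ketone; it introduces C20 at C10. Any epimerisation at C5 or C9 by the basic ylide only returns the more stable isomers already present.

Step 15
Reactants: 25 C10 (methoxymethylene) enol ether
Product: 26 C10 carbaldehyde (C20 formyl on C10; C10 epimers)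
Conditions: 1 M HCl, THF, 0 °C → rt
Reagents that add atoms: water, O
Why: Acid hydrolysis of the enol ether to the aldehyde; the tert-butyl ester and the hindered tertiary silyl ether are stable to dilute acid, and the C10 epimers converge in the next step.

Step 16
Reactants: 26 C10 carbaldehyde; 27 methyl acrylate
Product: 28 C10-quaternary aldehyde (methyl propanoate chain C1–C3 on the H5/H9 face, C20 formyl on the opposite face)
Conditions: KOt-Bu (cat.), t-BuOH/THF, 27 (excess), 0 °C → rt
Reagents that add atoms: none
Why: Base-catalysed Michael addition of an α,α-disubstituted aldehyde enolate to an acrylate; the much less acidic ester α-hydrogens are not involved. The acceptor approaches the C10 enolate from the face opposite the C5 side chain and the pseudo-axial C14, which sets the quaternary C10 with C1 on the H5 face and C20 syn to C14.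

Step 17
Reactants: 28 C10-quaternary aldehyde
Product: 30 tetracyclic 3-oxo 4-methyl 4-(tert-butyl ester) with C20 formyl and 6-vinyl groups (C18 equatorial, C19 axial and syn to C20), via potassium enolate 29 (not isolated)
Conditions: KOt-Bu, THF, 0 °C; then MeI, rt
Reagents that add atoms: iodomethane, CI
Why: Dieckmann condensation: the tert-butyl ester enolate (C4) attacks the methyl ester (C3), while the reverse ring closure is shut off because a tert-butyl ester is a poor acyl acceptor. The β-keto ester enolate is then methylated in the same flask on the face away from the axial C20 formyl group (1,3-diaxial shielding, as known for 3-oxo-4-carboalkoxy decalins with an angular substituent), leaving the ester axial.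

Step 18
Reactants: 30 tetracyclic 3-oxo 4-methyl 4-(tert-butyl ester) with C20 formyl and 6-vinyl groups
Product: 32 7,20-dialdehyde (3-oxo, 19-tert-butyl ester, 16-OSiEt3), via ozonide 31 (not isolated)
Conditions: O3, CH2Cl2, −78 °C; then Me2S, −78 °C → rt
Reagents that add atoms: ozone, [O-][O+]=O
Why: Ozonolysis of the only alkene with reductive work-up reveals C7 as the aldehyde under neutral conditions that do not epimerise C6.

Step 19
Reactants: 32 7,20-dialdehyde
Product: 33 3-oxo 7,20-dioic acid 19-tert-butyl ester (16-OSiEt3)
Conditions: NaClO2, NaH2PO4, 2-methylbut-2-ene, t-BuOH/H2O, rt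
Reagents that add atoms: sodium chlorite, [Na+].[O-]Cl=O
Why: Pinnick oxidation converts both the enolisable C7 aldehyde and the hindered neopentyl C20 aldehyde to acids under buffered conditions, so no ester hydrolysis is needed for these two carboxyls.

Step 20
Reactants: 33 3-oxo 7,20-dioic acid 19-tert-butyl ester
Product: 34 3-hydroxy 7,20-dioic acid 19-tert-butyl ester 16-O-triethylsilyl ether (3-OH axial, cis to C18)
Conditions: K[s-Bu3BH] (excess), THF, −78 → −40 °C; aq. NH4Cl
Reagents that add atoms: none
Why: The bulky trialkylborohydride attacks the C3 ketone along the equatorial trajectory and gives the axial alcohol cis to the C18 methyl, as known for 3-oxo gibberellins and 4,4-disubstituted 3-ketones. The carboxylates are inert, and a cold quench avoids retro-aldol opening of the alkoxide.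

Step 21
Reactants: 34 3-hydroxy 7,20-dioic acid 19-tert-butyl ester 16-O-triethylsilyl ether
Product: 35 target triacid CNP0183110.3 (3,16-dihydroxygibberellane-7,19,20-trioic acid)
Conditions: CF3CO2H/CH2Cl2/H2O, 0 °C → rt
Reagents that add atoms: none
Why: Acidolysis cleaves the tert-butyl ester by alkyl–oxygen fission (independent of the hindrance at C4) and removes the silyl ether. Water is present to return any C16 cation to the carbinol, and no base is used after the C3 hydroxyl is in place.

Compound list
1 | (−)-8-phenylmenthol, (1R,2S,5R)-5-methyl-2-(2-phenylpropan-2-yl)cyclohexan-1-ol | C[C@@H]1CC[C@H]([C@@H](C1)O)C(C)(C)c1ccccc1 | starting material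
2 | 2,2,6-trimethyl-4H-1,3-dioxin-4-one | CC1=CC(=O)OC(C)(C)O1 | starting material
3 | (−)-8-phenylmenthyl 3-oxobutanoate | C[C@@H]1CC[C@H]([C@@H](C1)OC(=O)CC(C)=O)C(C)(C)c1ccccc1 | intermediate
4 | allyl bromide | C=CCBr | starting material
5 | sodium lithium dianion of 3 (not isolated) | C[C@@H]1CC[C@H]([C@@H](C1)OC(=O)C=C([O-])[CH2-])C(C)(C)c1ccccc1.[Na+].[Li+] | intermediate
6 | (−)-8-phenylmenthyl 3-oxohept-6-enoate | C[C@@H]1CC[C@H]([C@@H](C1)OC(=O)CC(=O)CCC=C)C(C)(C)c1ccccc1 | intermediate
7 | propargyl bromide | C#CCBr | starting material
8 | sodium enolate of 6 (not isolated) | C[C@@H]1CC[C@H]([C@@H](C1)OC(=O)C=C([O-])CCC=C)C(C)(C)c1ccccc1.[Na+] | intermediate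
9 | (−)-8-phenylmenthyl 3-oxo-2-(prop-2-yn-1-yl)hept-6-enoate (both C8 epimers) | C[C@@H]1CC[C@H]([C@@H](C1)OC(=O)C(CC#C)C(=O)CCC=C)C(C)(C)c1ccccc1 | intermediate
10 | (−)-8-phenylmenthyl (1R,5R)-6-methylene-2-oxobicyclo[3.2.1]octane-1-carboxylate | C[C@@H]1CC[C@H]([C@@H](C1)OC(=O)[C@@]23C[C@@H](CCC2=O)C(=C)C3)C(C)(C)c1ccccc1 | intermediate
11 | (−)-8-phenylmenthyl (1R,5R,6R)-6-hydroxy-6-methyl-2-oxobicyclo[3.2.1]octane-1-carboxylate (OH exo) | C[C@@H]1CC[C@H]([C@@H](C1)OC(=O)[C@@]23C[C@@H](CCC2=O)[C@](C)(O)C3)C(C)(C)c1ccccc1 | intermediate
12 | (−)-8-phenylmenthyl (1R,5R,6R)-6-methyl-2-oxo-6-(triethylsilyloxy)bicyclo[3.2.1]octane-1-carboxylate | C[C@@H]1CC[C@H]([C@@H](C1)OC(=O)[C@@]23C[C@@H](CCC2=O)[C@](C)(O[Si](CC)(CC)CC)C3)C(C)(C)c1ccccc1 | intermediate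
13 | potassium C9(11)-enolate of 12 (not isolated) | C[C@@H]1CC[C@H]([C@@H](C1)OC(=O)[C@@]23C[C@@H](CC=C2[O-])[C@](C)(O[Si](CC)(CC)CC)C3)C(C)(C)c1ccccc1.[K+] | intermediate
14 | (−)-8-phenylmenthyl 6-methyl-6-(triethylsilyloxy)-2-(trifluoromethylsulfonyloxy)bicyclo[3.2.1]oct-2-ene-1-carboxylate | C[C@@H]1CC[C@H]([C@@H](C1)OC(=O)[C@@]23C[C@@H](CC=C2OS(=O)(=O)C(F)(F)F)[C@](C)(O[Si](CC)(CC)CC)C3)C(C)(C)c1ccccc1 | intermediate
15 | [6-methyl-6-(triethylsilyloxy)-2-(trifluoromethylsulfonyloxy)bicyclo[3.2.1]oct-2-en-1-yl]methanol | OC[C@@]12C[C@@H](CC=C1OS(=O)(=O)C(F)(F)F)[C@](C)(O[Si](CC)(CC)CC)C2 | intermediate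
16 | tributyl(1-ethoxyvinyl)stannane | C=C(OCC)[Sn](CCCC)(CCCC)CCCC | starting material
17 | [2-(1-ethoxyethenyl)-6-methyl-6-(triethylsilyloxy)bicyclo[3.2.1]oct-2-en-1-yl]methanol (not isolated) | OC[C@@]12C[C@@H](CC=C1C(=C)OCC)[C@](C)(O[Si](CC)(CC)CC)C2 | intermediate
18 | 1-[1-(hydroxymethyl)-6-methyl-6-(triethylsilyloxy)bicyclo[3.2.1]oct-2-en-2-yl]ethanone | OC[C@@]12C[C@@H](CC=C1C(C)=O)[C@](C)(O[Si](CC)(CC)CC)C2 | intermediate
19 | 1-[1-(hydroxymethyl)-6-methyl-6-(triethylsilyloxy)bicyclo[3.2.1]octan-2-yl]ethanone (C9 epimers) | OC[C@@]12C[C@@H](CCC1C(C)=O)[C@](C)(O[Si](CC)(CC)CC)C2 | intermediate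
20 | 2-acetyl-6-methyl-6-(triethylsilyloxy)bicyclo[3.2.1]octane-1-carbaldehyde (C9 epimers) | O=C[C@@]12C[C@@H](CCC1C(C)=O)[C@](C)(O[Si](CC)(CC)CC)C2 | intermediate
21 | tricyclic enone: C10 ketone, C5=C6, H9 syn to C15, 16-OSiEt3 | C1=C[C@@]23C[C@@H](CC[C@H]2C1=O)[C@](C)(O[Si](CC)(CC)CC)C3 | intermediate
22 | tert-butyl bromoacetate | BrCC(=O)OC(C)(C)C | starting material
23 | lithium C5(10)-enolate of the 6-vinyl ketone (not isolated) | [Li]OC1=C[C@H](C=C)[C@@]23C[C@@H](CC[C@H]21)[C@](C)(O[Si](CC)(CC)CC)C3 | intermediate
24 | tricyclic ketone: 6-vinyl on the C15 face, 5-(tert-butoxycarbonylmethyl) trans, C10 ketone | O=C(OC(C)(C)C)C[C@H]1[C@H](C=C)[C@@]23C[C@@H](CC[C@H]2C1=O)[C@](C)(O[Si](CC)(CC)CC)C3 | intermediate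
25 | C10 (methoxymethylene) enol ether of 24 (E/Z) | O=C(OC(C)(C)C)C[C@H]1[C@H](C=C)[C@@]23C[C@@H](CC[C@H]2C1=COC)[C@](C)(O[Si](CC)(CC)CC)C3 | intermediate
26 | C10 carbaldehyde (C10 epimers) | O=C(OC(C)(C)C)C[C@H]1[C@H](C=C)[C@@]23C[C@@H](CC[C@H]2C1C=O)[C@](C)(O[Si](CC)(CC)CC)C3 | intermediate
27 | methyl acrylate | C=CC(=O)OC | starting material
28 | C10-quaternary aldehyde with methyl propanoate chain (C1–C3) and C20 formyl | O=C(OC(C)(C)C)C[C@H]1[C@H](C=C)[C@@]23C[C@@H](CC[C@H]2[C@]1(C=O)CCC(=O)OC)[C@](C)(O[Si](CC)(CC)CC)C3 | intermediate
29 | potassium enolate of the tetracyclic 3-oxo 4-(tert-butyl ester) (not isolated) | [K+].[O-]C1=C(C(=O)OC(C)(C)C)[C@H]2[C@H](C=C)[C@@]34C[C@@H](CC[C@H]3[C@]2(C=O)CC1)[C@](C)(O[Si](CC)(CC)CC)C4 | intermediate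
30 | tetracyclic 3-oxo 4-methyl 4-(tert-butyl ester), C20 formyl, 6-vinyl, 16-OSiEt3 | C[C@]1(C(=O)OC(C)(C)C)[C@H]2[C@H](C=C)[C@@]34C[C@@H](CC[C@H]3[C@]2(C=O)CCC1=O)[C@](C)(O[Si](CC)(CC)CC)C4 | intermediate
31 | ozonide of 30 (1,2,4-trioxolane at C7; not isolated) | C[C@]1(C(=O)OC(C)(C)C)[C@H]2[C@H](C5OCOO5)[C@@]34C[C@@H](CC[C@H]3[C@]2(C=O)CCC1=O)[C@](C)(O[Si](CC)(CC)CC)C4 | intermediate
32 | 7,20-dialdehyde, 3-oxo, 19-tert-butyl ester, 16-OSiEt3 | C[C@]1(C(=O)OC(C)(C)C)[C@H]2[C@H](C=O)[C@@]34C[C@@H](CC[C@H]3[C@]2(C=O)CCC1=O)[C@](C)(O[Si](CC)(CC)CC)C4 | intermediate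
33 | 3-oxo 7,20-dioic acid 19-tert-butyl ester, 16-OSiEt3 | C[C@]1(C(=O)OC(C)(C)C)[C@H]2[C@H](C(=O)O)[C@@]34C[C@@H](CC[C@H]3[C@]2(C(=O)O)CCC1=O)[C@](C)(O[Si](CC)(CC)CC)C4 | intermediate
34 | 3-hydroxy 7,20-dioic acid 19-tert-butyl ester 16-O-triethylsilyl ether | C[C@]1(C(=O)OC(C)(C)C)[C@H]2[C@H](C(=O)O)[C@@]34C[C@@H](CC[C@H]3[C@]2(C(=O)O)CC[C@@H]1O)[C@](C)(O[Si](CC)(CC)CC)C4 | intermediate
35 | target triacid CNP0183110.3 | C[C@]1(C(=O)O)[C@H]2[C@H](C(=O)O)[C@@]34C[C@@H](CC[C@H]3[C@]2(C(=O)O)CC[C@@H]1O)[C@](C)(O)C4 | target

Total step count: 21. Longest linear sequence: 21 steps, from 1 and 2 to 35; 4, 7, 16, 22 and 27 enter as commercial materials.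

Least certain steps

Step 4 (key step). Most likely to go wrong: poor or reversed facial selectivity at the C8 radical, because the aryl group shields a radical that is flanked by two acyl groups and can rotate about the bond to the ester carbon. A lesser concern is hydrogen abstraction by the C13 radical before the second ring closure. Within the step, a chelating Lewis acid such as Yb(OTf)3 or the enantiomeric auxiliary are the first levers. The fallback replaces auxiliary control by resolution.
- It sets out from 2, 4, 7 and 1. Dioxinone 2 is heated with 2-(trimethylsilyl)ethanol to give 2-(trimethylsilyl)ethyl 3-oxobutanoate F1.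
- F1 is allylated with 4 through its dianion to 2-(trimethylsilyl)ethyl 3-oxohept-6-enoate F2 and propargylated with 7 to 2-(trimethylsilyl)ethyl 3-oxo-2-(prop-2-yn-1-yl)hept-6-enoate F3.
- Mn(OAc)3 in ethanol should close F3 to racemic 2-(trimethylsilyl)ethyl 6-methylene-2-oxobicyclo[3.2.1]octane-1-carboxylate F4.
- Bu4NF should free racemic 6-methylene-2-oxobicyclo[3.2.1]octane-1-carboxylic acid F5, a bridgehead β-keto acid that cannot decarboxylate through an enol.
- Steglich esterification of F5 with 1 should give 10 together with its (1S,5S) diastereomer F6, to be separated by chromatography or crystallisation. The route is rejoined at 10.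

Step 13. Most likely to go wrong: proton exchange between enolate 23 and the alkylated ketone, or slow alkylation at the hindered C5, so that the simple conjugate adduct or over-alkylated material forms. A lesser risk is approach of the cuprate from the C14 face. The fallback builds the C5 side chain in before ring B is closed.
- It sets out from 15. A Pd(PPh3)4-catalysed carbonylative Negishi coupling under CO with (3-tert-butoxy-3-oxopropyl)zinc iodide should give tert-butyl 4-[1-(hydroxymethyl)-6-methyl-6-(triethylsilyloxy)bicyclo[3.2.1]oct-2-en-2-yl]-4-oxobutanoate F7.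
- Hydrogenation over Pd/C should give the saturated keto ester F8, and Dess–Martin oxidation the keto aldehyde F9.
- KOH in methanol should close F9 to the 5-(tert-butoxycarbonylmethyl) cyclopentenone F10.
- Conjugate addition of lithium divinylcuprate to F10 gives the lithium enolate F11. Protonation under equilibrating conditions, in which the epimerisable C5 settles trans to the vinyl group, should give 24, where the route is rejoined.

Step 14. Most likely to go wrong: enolisation of the doubly α-branched C10 ketone by the basic ylide in place of addition, so that the ketone is returned. The fallback is a sulfur ylide and an epoxide rearrangement. From 24, dimethylsulfonium methylide (Me3SI, n-BuLi) should give the C10 spiro-epoxide F12. A Meinwald rearrangement with MgBr2·OEt2 at low temperature (hydride shift from C20) should then give 26 directly, bypassing 25.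

Step 16. Most likely to go wrong: slow deprotonation of the hindered formyl α-carbon, so that anionic polymerisation of the acrylate or retro-Michael loss outruns productive addition. The fallback is a Lewis-acid route through a preformed enol ether. From 26, silylation (Me3SiCl, Et3N, NaI, MeCN) should give the C10=C20 trimethylsilyl enol ether F13. A Mukaiyama–Michael addition of F13 to 27 with catalytic Me3SiNTf2 in CH2Cl2 at −78 °C, followed by aqueous work-up, should give 28.

Step 21. Most likely to go wrong: ionisation of the tertiary C16 carbinol in the strong acid, with elimination or a Wagner–Meerwein shift in the bicyclo[3.2.1]octane, or trifluoroacetylation of the hydroxyls. The fallback uses silyl transfer and then fluoride in place of protic acidolysis. From 34, Me3SiOTf and 2,6-lutidine in CH2Cl2 should convert the tert-butyl ester into a silyl ester without generating a carbocation at C16; mild aqueous work-up should then give the 16-O-triethylsilyl triacid F14. HF·pyridine in MeCN should remove the silyl ether and give 35.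

Further compounds
F1 | step 4 | 2-(trimethylsilyl)ethyl 3-oxobutanoate | CC(=O)CC(=O)OCC[Si](C)(C)C
F2 | step 4 | 2-(trimethylsilyl)ethyl 3-oxohept-6-enoate | C=CCCC(=O)CC(=O)OCC[Si](C)(C)C
F3 | step 4 | 2-(trimethylsilyl)ethyl 3-oxo-2-(prop-2-yn-1-yl)hept-6-enoate | C=CCCC(=O)C(CC#C)C(=O)OCC[Si](C)(C)C
F4 | step 4 | racemic 2-(trimethylsilyl)ethyl 6-methylene-2-oxobicyclo[3.2.1]octane-1-carboxylate | C=C1CC2(C(=O)OCC[Si](C)(C)C)CC1CCC2=O
F5 | step 4 | racemic 6-methylene-2-oxobicyclo[3.2.1]octane-1-carboxylic acid | C=C1CC2(C(=O)O)CC1CCC2=O
F6 | step 4 | (−)-8-phenylmenthyl (1S,5S)-6-methylene-2-oxobicyclo[3.2.1]octane-1-carboxylate | C[C@@H]1CC[C@H]([C@@H](C1)OC(=O)[C@]23C[C@H](CCC2=O)C(=C)C3)C(C)(C)c1ccccc1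
F7 | step 13 | tert-butyl 4-[1-(hydroxymethyl)-6-methyl-6-(triethylsilyloxy)bicyclo[3.2.1]oct-2-en-2-yl]-4-oxobutanoate | OC[C@@]12C[C@@H](CC=C1C(=O)CCC(=O)OC(C)(C)C)[C@](C)(O[Si](CC)(CC)CC)C2
F8 | step 13 | tert-butyl 4-[1-(hydroxymethyl)-6-methyl-6-(triethylsilyloxy)bicyclo[3.2.1]octan-2-yl]-4-oxobutanoate (C9 epimers) | OC[C@@]12C[C@@H](CCC1C(=O)CCC(=O)OC(C)(C)C)[C@](C)(O[Si](CC)(CC)CC)C2
F9 | step 13 | tert-butyl 4-[1-formyl-6-methyl-6-(triethylsilyloxy)bicyclo[3.2.1]octan-2-yl]-4-oxobutanoate (C9 epimers) | O=C[C@@]12C[C@@H](CCC1C(=O)CCC(=O)OC(C)(C)C)[C@](C)(O[Si](CC)(CC)CC)C2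
F10 | step 13 | tricyclic enone with 5-(tert-butoxycarbonylmethyl) group (C10 ketone, C5=C6) | O=C(OC(C)(C)C)CC1=C[C@@]23C[C@@H](CC[C@H]2C1=O)[C@](C)(O[Si](CC)(CC)CC)C3
F11 | step 13 | lithium C5(10)-enolate of 24 | [Li]OC1=C(CC(=O)OC(C)(C)C)[C@H](C=C)[C@@]23C[C@@H](CC[C@H]21)[C@](C)(O[Si](CC)(CC)CC)C3
F12 | step 14 | C10 spiro-epoxide of 24 (C10 epimers) | O=C(OC(C)(C)C)C[C@H]1[C@H](C=C)[C@@]23C[C@@H](CC[C@H]2C14CO4)[C@](C)(O[Si](CC)(CC)CC)C3
F13 | step 16 | C10=C20 trimethylsilyl enol ether of 26 | O=C(OC(C)(C)C)C[C@H]1[C@H](C=C)[C@@]23C[C@@H](CC[C@H]2C1=CO[Si](C)(C)C)[C@](C)(O[Si](CC)(CC)CC)C3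
F14 | step 21 | 16-O-triethylsilyl ether of the target triacid | C[C@]1(C(=O)O)[C@H]2[C@H](C(=O)O)[C@@]34C[C@@H](CC[C@H]3[C@]2(C(=O)O)CC[C@@H]1O)[C@](C)(O[Si](CC)(CC)CC)C4
A1 | alternative 1 | gibberellin 7-aldehyde 19,20-dimethyl ester 3-O-tert-butyldimethylsilyl ether | C[C@]1(C(=O)OC)[C@H]2[C@H](C=O)[C@@]34C[C@@H](CC[C@H]3[C@]2(C(=O)OC)CC[C@@H]1O[Si](C)(C)C(C)(C)C)[C@](C)(O)C4
A2 | alternative 1 | 6-mesyloxy-7-hydroxy ent-kauranoid 19,20-dimethyl ester (mesylate equatorial) | C[C@]1(C(=O)OC)[C@H]2[C@H](OS(C)(=O)=O)[C@H](O)[C@@]34C[C@@H](CC[C@H]3[C@]2(C(=O)OC)CC[C@@H]1O[Si](C)(C)C(C)(C)C)[C@](C)(O)C4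
A3 | alternative 2 | 11,12-dichloro-9(11)-ene bicyclo[3.2.1]octene tetracycle | C[C@]1(C(=O)OC)[C@H]2[C@H](C(=O)OC)[C@@]34C[C@@H]([C@@H](Cl)C(Cl)=C3[C@]2(C(=O)OC)CC[C@@H]1O[Si](C)(C)C(C)(C)C)[C@](C)(OC(C)=O)C4
A4 | alternative 2 | C9=C12 norbornene tetracycle | C[C@]1(C(=O)OC)[C@H]2[C@H](C(=O)OC)[C@@]34C[C@@H](C=C3[C@]2(C(=O)OC)CC[C@@H]1O[Si](C)(C)C(C)(C)C)[C@](C)(OC(C)=O)C4
A5 | alternative 3 | tetracyclic 1-ene with C4 formyl and benzyloxymethyl groups at C4 and C10 | O=C[C@]1(COCc4ccccc4)[C@H]2[C@H](C(=O)OC)[C@@]36C[C@@H](CC[C@H]3[C@]2(COCc5ccccc5)C=C[C@@H]1O[Si](C(C)C)(C(C)C)C(C)C)[C@](C)(O)C6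
A6 | alternative 3 | bicyclo[3.2.1]octane triene with (E)-enal on the C6 arm and silyloxydiene on C9 | O=C/C(COCc1ccccc1)=C/[C@H](C(=O)OC)[C@@]23C[C@@H](CC[C@H]2/C(COCc2ccccc2)=C/C=C/O[Si](C(C)C)(C(C)C)C(C)C)[C@](C)(O)C3
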